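(The data were computed from invented constants; noise was put on by code.)

Early times are the ones to watch on a repeat, for they show how much target each enzyme molecule has turned out.

common to all: starting material 20 mM

| run | second substrate | enzyme | remark | time |
|---|---|---|---|---|
| Sunday's | 0.70 equiv | 2.8 × 10⁻⁴ mol% | run made earlier |  |
| Saturday's | 0.70 equiv | 4.1 × 10⁻⁴ mol% | run made earlier |  |
| flask | 0.700 equiv | 5.5 × 10⁻⁴ mol% |  | 1.0 h |

| Sunday's: time / min | Sunday's: target / % | Saturday's: time / min | Saturday's: target / % |
|---|---|---|---|
| 1.50 | 10.3 | 1.50 | 15.8 |
| 4.00 | 19.7 | 4.00 | 25.5 |
| 8.00 | 22.2 | 8.00 | 29.0 |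
| 15.0 | 23.5 | 15.0 | 27.5 |
| 40.0 | 20.2 | 40.0 | 25.1 |

(each reading ± 1 percentage point)

- when, up to 1.0 h, the flask holds most target
- the amount of target, in percent of the starting material charged, at that time



At 1.50 min, Saturday's run held 15.8% on 4.1 × 10⁻⁴ mol% of enzyme, a net turnover frequency of 25700 /min. Sunday's reading gave 24500 /min, about the same, so I took the pace per enzyme as fixed at this charge.

From it I reckoned a turnover clock, the time the enzyme needs at that early net pace to turn out as much target as the charge of second substrate: 4.95 min for the flask, against 6.65 min for Saturday's run and 9.73 min for Sunday's. The highest readings stood at 8.00 min on Saturday and 15.0 min on Sunday, each somewhat later than its clock. Scaling Saturday's reading, I expected the flask's peak at 0.0994 h.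

The forecast differed, with 0.13 h (0.08 h to 0.25 h) and 34.5% (31% to 38%), on these grounds: “The stall comes far too early for substrate to have run out, so the enzyme is probably dying”.

The flask peaked at 0.113 h with 32.3%, inside both ranges and 1.3 percentage points above the forecast's low end.

    starting material + target → side product (k = 0.240 /M/s)
    starting material + enzyme ⇌ starting complex (K = 38.0 /M, k = 1.80 × 10⁶ /M/s)
    second substrate + starting complex ⇌ ternary complex (K = 75.0 /M, k = 8.30 × 10⁶ /M/s)
    ternary complex → enzyme + target (k = 2000 /s)

That peak came 1.37 clocks in. Early on, at 0.0371 h, the flask made target 2.23 times faster than it used it up. By the conversion of starting material and target into side product alone, with starting material as charged, the half-life of target is 2.4 min, shorter than the flask's clock of 4.95 min. A neighbour flask with 0.0022 mol% of enzyme has, reckoned at the same pace, a clock of 1.24 min, shorter than that half-life, and its highest amount of target is 50.8%.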